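## Structural features

Betaethrin E (23) is an achiral diaryl ether: two tetrasubstituted benzene rings are joined only through the oxygen between C1 of ring A and C1' of ring B, and there is no stereocentre, so no stereochemical relationship has to be set. Ring A is numbered C1 (ether carbon), C2 (CH2O–hexadecanoyl), C4 (OMe) and C6 (OH); ring B is numbered C1' (ether carbon), C3' (CH3), C5' (OH) and C6' (CO2Me); C3, C5, C2' and C4' carry hydrogen. The ether oxygen is crowded, with C2 and C6 flanking it on ring A and the ester carbon C6' flanking it on ring B, which makes a late Ullmann or SNAr arylation of a 2,6-disubstituted phenol unattractive. The fragile parts are the benzylic ester (base, nucleophiles, hydrogenolysis, transesterification), the methyl ester hydrogen-bonded to the C5' phenol, and the electron-rich ring A, which is easily oxidised or alkylated. The real difficulty is twofold: making the hindered C1–O–C1' link, and telling five oxygens apart so that only the benzylic one is acylated and two phenols end up free. The key step uses the pattern of ring B: the ester carbon C6' lies between the oxygen-bearing carbons C1' and C5', the methyl on C3' is para to the ester, and C2' and C4' are unsubstituted. This is what a 4-oxy-6-methyl-2-pyrone-3-carboxylate gives (C3, C4, C5, C6 become C6', C5', C4', C3') once an alkyne has added across C3 and C6 and CO2 has left; the alkyne carbons become C1' and C2', and the ether oxygen arrives on the alkyne, so the crowded C–O bond is never made by coupling.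

## Logic of the disconnections

23 from 22. The O–CH2 bond of the methoxymethyl acetal on the C6 oxygen is cut last. The C6 phenol must stay masked until the benzylic oxygen carries its acyl chain, and an acetal can be removed without base or nucleophile, which the benzylic ester would not tolerate. The gain is a clean distinction between the C6 oxygen and the benzylic oxygen. The forward step must cleave the acetal without exchanging either ester and without letting the released one-carbon electrophile attack ring A.

22 from 20 and 21. The ester C–O bond at the benzylic oxygen is cut, because the C16 chain is a purchasable acyl donor and is best attached after all strongly basic and thermal steps. This removes half of the carbon atoms and the most base-labile group. The forward acylation must prefer the primary alcohol of 20 over its C5' phenol, which is helped by the hydrogen bond of that phenol to the C6' ester.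

20 from 18 through 19. The O–acetyl bond on C5' and the O–Si bond on the benzylic oxygen are cut. Both groups only serve the ring construction: the acetate tunes the diene, the silyl ether survives the organolithium used to make the alkyne. Removing them in one flask keeps the end game at three steps. Methanolysis and fluoride must leave the acetal and the methyl ester untouched.

18 from 11 and 16. Two bonds of ring B, C1'–C6' and C2'–C3', are cut, and CO2 is formally put back as a bridge between C6' and C3'. The cut is made here because the substitution pattern of ring B maps onto 16 atom for atom and because the ether oxygen then comes in on 11. The molecule falls into two pieces of similar size, and the hindered aryl–O–aryl bond is traded for an O–alkyne bond made from a phenoxide. The forward step needs one regiochemistry (aryloxy carbon next to the ester carbon) and partners that tolerate heating.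

11 from 8, and 8 from 6 and 7. The alkyne is traced to a 1,2-dichlorovinyl ether, and the O–C(sp2) bond is then cut to the phenol 6 and the two-carbon unit 7. This reduces the alkyne to a phenol plus a commodity chemical. The forward sequence needs a ring A that survives carbonate in hot DMF and an alkyllithium at low temperature, which is why the benzylic oxygen is a silyl ether and the C6 oxygen an acetal, and neither is an ester.

6 from 5, and 5 from 4. The O–Si bond is cut, then the benzylic alcohol is taken back to the aldehyde. The aldehyde is kept as long as possible because it makes the two catechol oxygens unequal. The forward steps need silylation of a primary alcohol in preference to a hindered phenol and a hydride reduction that leaves the acetal.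

4 from 3, 3 from 2, and 2 from 1. The acetal O–C bond on the future C6 oxygen is cut, then the aryl C–O bond (back to C–Br), then the C–Br bond. This leads to a cheap salicylaldehyde that already has the methoxy group and the one-carbon substituent in place. The alkylation must choose the oxygen remote from the formyl group, and the hydroxylation must tolerate the aldehyde.

16 from 15, and 15 from 12 and 13. The O–acetyl bond is cut, then the lactone O1–C2 bond and the C3–C4 bond of the pyrone. 15 is deliberately not approached by acylating a preformed 4-hydroxypyrone at C3, where O-acylation and reaction at the ring methyl compete; C-acylation of 12 by 13 places the ester at C3 without ambiguity. The forward step needs C- over O-acylation of the malonate and lactonisation of the resulting chain.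

## Other disconnections considered

Alternative 1: The cut is made inside the ester of ring B. The methyl ester and the C6 phenol of 23 are traced to the lactone of depsidone A2, and A2 to xanthone A1 by taking out the oxygen between the carbonyl carbon and C6 of ring A. Forward, a strong peracid would add to the ketone of A1, and in the Criegee intermediate C6 of ring A would migrate from carbon to oxygen (Baeyer–Villiger oxidation). This forms the C6–O bond and widens the pyranone to the seven-membered dioxepinone; methanolysis of A2 would then free the C6 phenol and form the methyl ester in one operation. In its favour, A1 belongs to a class assembled by robust acylation and SNAr chemistry, the tricycle fixes the positions of ether, ester and future phenol, and no sensitive alkyne is needed. On reagent stability, and in the way the C6 hydroxyl appears without a protecting group, it is the better plan. Against it, the ketone of A1 is flanked by two aryl rings and conjugated with the ring oxygen, so it should be a poor acceptor for peracids, and conditions that force the addition would also threaten the methoxy-substituted ring A. The outcome further depends on ring A migrating in preference to ring B, a balance between two ortho-oxygenated aryl groups that only the triflate tilts. After methanolysis the triflate must still become the C5' hydroxyl and the benzylic acetate must be exchanged for the C16 ester next to a free, non-chelated C6 phenol. In comparison, both plans avoid a hindered diaryl ether coupling (equal on structure). The cycloaddition draws its regiochemistry from matched polarisation of both partners, whereas the oxygen insertion rests on a migratory preference that is harder to predict. A1 should need about as many steps as 11 and 16 together and the end game is no shorter, so no saving is expected.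

Alternative 2: Ring A is cut between C1 and C2. Benzoate A4 is traced to the open chain A3, in which C6 is a ketone, C4 is masked as a methyl enol ether, C2 is the ketone of an α-keto ester, and the ring B aryloxy group already sits on C1. Forward, a mild base would deprotonate the aryloxy-bearing methylene, the carbanion would add to the C2 ketone (6-(enolendo)-exo-trig aldol), and loss of water and enolisation would give the aromatic ring with the C6 phenol free. In its favour, the ether is made beforehand by simple O-alkylation of a ring B phenol, so the hindered arylation disappears just as in the chosen plan (equal). The conditions are mild, with no organolithium, no dichloroacetylene and no heating, which is better on practicality. Against it, A3 has several acidic sites: the C5 methylene competes with C1, and enolate oxygens can close onto C2 or C4 to give pyranone or furanone by-products. The enol ether must also hold the E geometry that brings C2 and C5 together. A4 then carries two aryl methyl esters, and only the ring A ester may be reduced to the CH2OH group; the chosen plan has no such problem because its benzylic carbon arrives at the alcohol oxidation level. In comparison, the aldol–aromatisation is simple but the chain has competing modes of closure, while the cycloaddition has essentially one. On step count the alternative could be two or three steps shorter, which is better, but only if the ester differentiation works; changing the ring B ester to solve it would use up the advantage.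

Alternative 3: Ring A is taken apart at C1–C6, C5–C6, C3–C4 and C2–C3. Phenol A7 is traced to diazoketone A5, which carries C1, C2, C3 and C6 with the ring B aryloxy group on C1, and to methoxyacetylene A6, which supplies C4 and C5. Forward, irradiation of A5 would trigger a Wolff rearrangement (vinyl shift, C2–C3) to an aryloxy vinylketene. A (2+2) cycloaddition with A6 (C5–C6 and C3–C4), four-electron opening of the cyclobutenone, six-electron electrocyclisation (C1–C6) and tautomerisation would then give A7 (Danheiser benzannulation). In its favour, the step is highly convergent and its regiochemistry comes from the same ketene/ynol ether polarity the chosen plan relies on (equal). The C6 hydroxyl appears free, and A7 is only desilylation, acylation and acetal cleavage away from 23, so the total could be three or four steps shorter, which is better on step count. Against it, the precedent for this benzannulation lies with carbon-substituted vinyl diazoketones. Here the vinyl group is an enol ether whose aryloxy-bearing terminus must take part in the electrocyclisation, and the benzoate chromophore of ring B competes for light. A6 is volatile, unstable and must be prepared, and the diazo compound and photochemistry limit scale. A7 also has the C6 phenol free beside the benzylic alcohol at the acylation stage, a harder selectivity problem than in 20, where the only free phenol is the chelated C5' one. In comparison, both plans use an oxygen-substituted alkyne as the polarised two-carbon partner and both avoid a diaryl ether coupling. The chosen plan asks for two thermal events (cycloaddition, CO2 loss) of a well-precedented type, whereas this one asks for four events in sequence under irradiation on an unusual ketene; it is shorter on paper but less secure.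

Key step: step 10

Remark on the chemistry: diketene (13) is taken as the purchasable stabilised reagent; 17 is racemic and transient, and every isolated compound is achiral.

## Steps

Step 1
Reactants: 1 2-hydroxy-5-methoxybenzaldehyde
Product: 2 3-bromo-2-hydroxy-5-methoxybenzaldehyde
Conditions: Br2 (1.05 equiv), NaOAc, AcOH, rt
Reagents that add atoms: bromine, BrBr
Why: Electrophilic aromatic bromination directed by the hydroxyl group: its para position is blocked by methoxy, so substitution should go to the free ortho position, and the acetate buffer removes HBr.

Step 2
Reactants: 2 3-bromo-2-hydroxy-5-methoxybenzaldehyde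
Product: 3 2,3-dihydroxy-5-methoxybenzaldehyde
Conditions: NaOH (aq), CuSO4 (cat.), reflux, N2; then HCl
Reagents that add atoms: sodium hydroxide, [Na+].[OH-]
Why: Copper-catalysed hydrolysis of the aryl bromide (Ullmann-type hydroxylation) is a standard way from ortho-bromophenols to catechols; the substrate is a phenoxide under these conditions, which deactivates the formyl group toward Cannizzaro disproportionation, and exclusion of air protects the catechol.

Step 3
Reactants: 3 2,3-dihydroxy-5-methoxybenzaldehyde
Product: 4 2-hydroxy-5-methoxy-3-(methoxymethoxy)benzaldehyde
Conditions: NaH (2.2 equiv), THF–DMF, 0 °C; MOMCl (1.0 equiv), 0 °C to rt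
Reagents that add atoms: chloromethyl methyl ether, COCCl
Why: In the dianion the oxide next to the formyl group is delocalised into the carbonyl and held in a sodium chelate, so the remote oxide is the stronger nucleophile and one equivalent of the chloride should alkylate it selectively (Williamson etherification).

Step 4
Reactants: 4 2-hydroxy-5-methoxy-3-(methoxymethoxy)benzaldehyde
Product: 5 2-(hydroxymethyl)-4-methoxy-6-(methoxymethoxy)phenol
Conditions: NaBH4, MeOH, 0 °C
Reagents that add atoms: none
Why: Hydride reduction of the aryl aldehyde to the benzylic alcohol; the acetal and the aryl ethers do not react with NaBH4.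

Step 5
Reactants: 5 2-(hydroxymethyl)-4-methoxy-6-(methoxymethoxy)phenol
Product: 6 2-({[tert-butyl(dimethyl)silyl]oxy}methyl)-4-methoxy-6-(methoxymethoxy)phenol
Conditions: TBSCl (1.05 equiv), imidazole, CH2Cl2, 0 °C
Reagents that add atoms: tert-butyldimethylsilyl chloride, CC(C)(C)[Si](C)(C)Cl
Why: The primary benzylic hydroxyl is silylated much faster than the phenol, which is hindered by two ortho substituents and hydrogen-bonded to its neighbours, so one equivalent of silyl chloride at 0 °C should give the mono-ether.

Step 6
Reactants: 6 2-({[tert-butyl(dimethyl)silyl]oxy}methyl)-4-methoxy-6-(methoxymethoxy)phenol; 7 trichloroethylene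
Product: 8 tert-butyl({2-[(E)-1,2-dichloroethenoxy]-5-methoxy-3-(methoxymethoxy)phenyl}methoxy)dimethylsilane
Conditions: 7 (3 equiv), K2CO3, DMF, 70 °C
Reagents that add atoms: none
Why: K2CO3 eliminates HCl from 7 to dichloroacetylene, which is formed and consumed in the flask; the phenoxide of 6 adds to it and the vinyl anion is protonated anti, a known route from phenols to (E)-1,2-dichlorovinyl ethers, and the silyl ether and acetal are inert to carbonate.

Step 7
Reactants: 8 tert-butyl({2-[(E)-1,2-dichloroethenoxy]-5-methoxy-3-(methoxymethoxy)phenyl}methoxy)dimethylsilane
Product: 11 tert-butyl{[2-(ethynyloxy)-5-methoxy-3-(methoxymethoxy)phenyl]methoxy}dimethylsilane, via chloroethynyl ether 9 (not isolated), via lithium acetylide 10 (not isolated)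
Conditions: n-BuLi (2.5 equiv), THF, −78 to −40 °C; H2O, −78 °C
Reagents that add atoms: none
Why: The first equivalent of n-BuLi removes the vinylic proton and the anion expels chloride to give 9; chlorine–lithium exchange with the second equivalent gives 10, which is protonated on quenching; this is the standard conversion of dichlorovinyl ethers into terminal ynol ethers, and at −78 °C lithiation ortho to the acetal and attack at silicon are not expected to compete.

Step 8
Reactants: 12 dimethyl malonate; 13 diketene
Product: 15 methyl 4-hydroxy-6-methyl-2-oxo-2H-pyran-3-carboxylate, via acetoacetylmalonate enolate 14 (not isolated)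
Conditions: NaH (2.0 equiv), THF, 0 °C; 13, 0 °C to reflux; then HCl (aq)
Reagents that add atoms: none
Why: The sodium enolate of 12 is C-acylated by the β-lactone carbonyl of 13 (acetoacetylation), and the dianion of the resulting 3,5-dioxo ester 14 closes through its enolate oxygen onto a malonate ester with loss of methoxide, the usual lactonisation of such chains to 4-hydroxy-2-pyrones; the ester is thereby placed unambiguously at C3.

Step 9
Reactants: 15 methyl 4-hydroxy-6-methyl-2-oxo-2H-pyran-3-carboxylate
Product: 16 methyl 4-(acetyloxy)-6-methyl-2-oxo-2H-pyran-3-carboxylate
Conditions: AcCl, Et3N, CH2Cl2, −20 to 0 °C; filtration, no aqueous work-up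
Reagents that add atoms: acetyl chloride, CC(=O)Cl
Why: The acidic enol is O-acylated at O4; the acetate lowers the donor strength of that oxygen and removes an acidic hydroxyl that would protonate the ynol ether; the product is a vinylogous mixed anhydride and is therefore isolated without water and used promptly.

Step 10
Reactants: 11 tert-butyl{[2-(ethynyloxy)-5-methoxy-3-(methoxymethoxy)phenyl]methoxy}dimethylsilane; 16 methyl 4-(acetyloxy)-6-methyl-2-oxo-2H-pyran-3-carboxylate
Product: 18 methyl 2-(acetyloxy)-6-[2-({[tert-butyl(dimethyl)silyl]oxy}methyl)-4-methoxy-6-(methoxymethoxy)phenoxy]-4-methylbenzoate, via bridged bicyclic lactone 17 (not isolated)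
Conditions: 16 (1.5 equiv), toluene, 100 °C, slow addition of 11, Ar
Reagents that add atoms: none
Why: The electron-poor diene of 16 (lactone carbonyl and C3 ester, with the C4 oxygen tamed as an acetate) and the electron-rich alkyne of 11 combine in an inverse-electron-demand Diels–Alder reaction whose leading bond joins the nucleophilic CH terminus of 11 to C6 of the pyrone, the vinylogous acceptor position of the dienoate, while the aryloxy carbon closes onto C3. This gives the 2-oxabicyclo[2.2.2]octadienone 17, which should lose CO2 by retro-Diels–Alder reaction at the reaction temperature and so deliver arene 18. The closest known reaction type is the cycloaddition–decarboxylation of 3-alkoxycarbonyl-2-pyrones with ynamines, ketene acetals and enol ethers to give oxygenated benzoates. Ring B is thus closed by an intermolecular (4+2) cycloaddition that forms C1'–C6' and C2'–C3', followed by cycloreversion, and not by cyclisation of a tethered chain. The two bridgehead stereocentres of 17 vanish on aromatisation, so 18 has none and no stereocontrol is needed. The step needs one regiochemistry, aryloxy carbon next to the ester carbon, and this is secured by the matched polarisation of the partners: oxygen donation makes the CH carbon of 11 the nucleophile, and the twist imposed by the two ortho substituents of ring A keeps the oxygen lone pair conjugated with the alkyne rather than with the arene. Chemoselectivity rests on the absence of β-hydrogens in the aryl ynol ether (no retro-ene path to a ketene) and on slow addition of 11 to an excess of 16, which keeps oligomerisation of the alkyne behind the cycloaddition.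

Step 11
Reactants: 18 methyl 2-(acetyloxy)-6-[2-({[tert-butyl(dimethyl)silyl]oxy}methyl)-4-methoxy-6-(methoxymethoxy)phenoxy]-4-methylbenzoate
Product: 20 methyl 2-hydroxy-6-[2-(hydroxymethyl)-4-methoxy-6-(methoxymethoxy)phenoxy]-4-methylbenzoate, via phenol silyl ether 19 (not isolated)
Conditions: K2CO3, MeOH, 0 °C to rt; evaporate; TBAF, THF, 0 °C to rt
Reagents that add atoms: none
Why: K2CO3 in methanol transesterifies the aryl acetate (exchange at the methyl ester is degenerate) and leaves the alkyl silyl ether; fluoride then cleaves the Si–O bond; the acetal and the diaryl ether are inert to both reagents.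

Step 12
Reactants: 20 methyl 2-hydroxy-6-[2-(hydroxymethyl)-4-methoxy-6-(methoxymethoxy)phenoxy]-4-methylbenzoate; 21 hexadecanoyl chloride (palmitoyl chloride)
Product: 22 methyl 2-[2-(hexadecanoyloxymethyl)-4-methoxy-6-(methoxymethoxy)phenoxy]-6-hydroxy-4-methylbenzoate
Conditions: 21 (1.05 equiv), pyridine, CH2Cl2, −20 to 0 °C
Reagents that add atoms: none
Why: Acylation of the primary benzylic alcohol by the acid chloride with pyridine is much faster than that of the C5' phenol, which is hydrogen-bonded to and flanked by the C6' ester; one equivalent at low temperature without an acyl-transfer catalyst should give the mono-ester.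

Step 13
Reactants: 22 methyl 2-[2-(hexadecanoyloxymethyl)-4-methoxy-6-(methoxymethoxy)phenoxy]-6-hydroxy-4-methylbenzoate
Product: 23 betaethrin E, methyl 2-[2-(hexadecanoyloxymethyl)-6-hydroxy-4-methoxyphenoxy]-6-hydroxy-4-methylbenzoate
Conditions: ZnBr2, n-PrSH, CH2Cl2, 0 °C
Reagents that add atoms: none
Why: ZnBr2 activates the acetal and the thiol captures the methoxymethyl cation, so the phenol is released under aprotic conditions in minutes; no alcohol or aqueous acid is present that could transesterify the benzylic or the methyl ester, and the cation cannot alkylate the electron-rich ring A.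

## Compound list

1 | 2-hydroxy-5-methoxybenzaldehyde | COc1ccc(O)c(C=O)c1 | starting material
2 | 3-bromo-2-hydroxy-5-methoxybenzaldehyde | COc1cc(Br)c(O)c(C=O)c1 | intermediate
3 | 2,3-dihydroxy-5-methoxybenzaldehyde | COc1cc(O)c(O)c(C=O)c1 | intermediate
4 | 2-hydroxy-5-methoxy-3-(methoxymethoxy)benzaldehyde | COCOc1cc(OC)cc(C=O)c1O | intermediate
5 | 2-(hydroxymethyl)-4-methoxy-6-(methoxymethoxy)phenol | COCOc1cc(OC)cc(CO)c1O | intermediate
6 | 2-({[tert-butyl(dimethyl)silyl]oxy}methyl)-4-methoxy-6-(methoxymethoxy)phenol | COCOc1cc(OC)cc(CO[Si](C)(C)C(C)(C)C)c1O | intermediate
7 | trichloroethylene | ClC=C(Cl)Cl | starting material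
8 | tert-butyl({2-[(E)-1,2-dichloroethenoxy]-5-methoxy-3-(methoxymethoxy)phenyl}methoxy)dimethylsilane | Cl/C=C(/Cl)Oc1c(CO[Si](C)(C)C(C)(C)C)cc(OC)cc1OCOC | intermediate
9 | tert-butyl({2-[(chloroethynyl)oxy]-5-methoxy-3-(methoxymethoxy)phenyl}methoxy)dimethylsilane | ClC#COc1c(CO[Si](C)(C)C(C)(C)C)cc(OC)cc1OCOC | intermediate
10 | {[2-({[tert-butyl(dimethyl)silyl]oxy}methyl)-4-methoxy-6-(methoxymethoxy)phenoxy]ethynyl}lithium | [Li]C#COc1c(CO[Si](C)(C)C(C)(C)C)cc(OC)cc1OCOC | intermediate
11 | tert-butyl{[2-(ethynyloxy)-5-methoxy-3-(methoxymethoxy)phenyl]methoxy}dimethylsilane | C#COc1c(CO[Si](C)(C)C(C)(C)C)cc(OC)cc1OCOC | intermediate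
12 | dimethyl malonate | COC(=O)CC(=O)OC | starting material
13 | diketene (4-methylideneoxetan-2-one) | C=C1CC(=O)O1 | starting material
14 | dimethyl 2-(3-oxobutanoyl)propanedioate (present as its sodium enolate) | CC(=O)CC(=O)C(C(=O)OC)C(=O)OC | intermediate
15 | methyl 4-hydroxy-6-methyl-2-oxo-2H-pyran-3-carboxylate | COC(=O)C1=C(O)C=C(C)OC1=O | intermediate
16 | methyl 4-(acetyloxy)-6-methyl-2-oxo-2H-pyran-3-carboxylate | COC(=O)C1=C(OC(C)=O)C=C(C)OC1=O | intermediate
17 | methyl 5-(acetyloxy)-8-[2-({[tert-butyl(dimethyl)silyl]oxy}methyl)-4-methoxy-6-(methoxymethoxy)phenoxy]-1-methyl-3-oxo-2-oxabicyclo[2.2.2]octa-5,7-diene-4-carboxylate (racemic; the two bridgeheads are fixed relative to each other by the bicycle) | COC(=O)C12C(=O)OC(C)(C=C1OC(C)=O)C=C2Oc1c(CO[Si](C)(C)C(C)(C)C)cc(OC)cc1OCOC | intermediate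
18 | methyl 2-(acetyloxy)-6-[2-({[tert-butyl(dimethyl)silyl]oxy}methyl)-4-methoxy-6-(methoxymethoxy)phenoxy]-4-methylbenzoate | COC(=O)c1c(OC(C)=O)cc(C)cc1Oc1c(CO[Si](C)(C)C(C)(C)C)cc(OC)cc1OCOC | intermediate
19 | methyl 2-[2-({[tert-butyl(dimethyl)silyl]oxy}methyl)-4-methoxy-6-(methoxymethoxy)phenoxy]-6-hydroxy-4-methylbenzoate | COC(=O)c1c(O)cc(C)cc1Oc1c(CO[Si](C)(C)C(C)(C)C)cc(OC)cc1OCOC | intermediate
20 | methyl 2-hydroxy-6-[2-(hydroxymethyl)-4-methoxy-6-(methoxymethoxy)phenoxy]-4-methylbenzoate | COC(=O)c1c(O)cc(C)cc1Oc1c(CO)cc(OC)cc1OCOC | intermediate
21 | hexadecanoyl chloride (palmitoyl chloride) | CCCCCCCCCCCCCCCC(=O)Cl | starting material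
22 | methyl 2-[2-(hexadecanoyloxymethyl)-4-methoxy-6-(methoxymethoxy)phenoxy]-6-hydroxy-4-methylbenzoate | CCCCCCCCCCCCCCCC(=O)OCc1cc(OC)cc(OCOC)c1Oc1cc(C)cc(O)c1C(=O)OC | intermediate
23 | betaethrin E, methyl 2-[2-(hexadecanoyloxymethyl)-6-hydroxy-4-methoxyphenoxy]-6-hydroxy-4-methylbenzoate | CCCCCCCCCCCCCCCC(=O)OCc1cc(OC)cc(O)c1Oc1cc(C)cc(O)c1C(=O)OC | target

## Step count and least certain steps

Total step count: 13. Longest linear sequence: 11 steps (steps 1 to 7, then 10 to 13); steps 8 and 9 are the two-step side branch to 16.

Key step, step 10. The most likely failure is that the ynol ether is consumed by oligomerisation, or by addition of traces of acid or water, before it reaches the diene, because the C4 oxygen still feeds electron density into the pyrone and slows the cycloaddition. A second possibility is attack of the nucleophilic alkyne carbon at C4 of 16 with expulsion of acetate. The fallback sets out from 6 and returns at 19; it makes the ether bond by SNAr instead of by ring construction. Commercial 2,6-difluoro-4-methylbenzoic acid is esterified (MeI, K2CO3, DMF) to methyl 2,6-difluoro-4-methylbenzoate F1. The phenoxide of 6 (Cs2CO3, DMSO, 90 °C) displaces one fluoride to give methyl 2-[2-({[tert-butyl(dimethyl)silyl]oxy}methyl)-4-methoxy-6-(methoxymethoxy)phenoxy]-6-fluoro-4-methylbenzoate F2. The remaining fluoride, still ortho to the ester, is exchanged for hydroxyl with acetohydroxamic acid and K2CO3 in DMSO at 80 °C (O-arylation, then Lossen-type fragmentation). This gives 19, which continues with the fluoride stage of step 11.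

Step 7. The terminal ynol ether may be lost during isolation through acid-catalysed hydration on silica or oligomerisation of the neat compound; deprotonation ortho to the acetal becomes a further risk if the temperature drifts upward. The fallback sets out from 8 and returns at 11; it carries the alkyne in C-protected form. Acetylide 10, generated as before, is quenched with Me3SiCl to give tert-butyl{[5-methoxy-3-(methoxymethoxy)-2-{[(trimethylsilyl)ethynyl]oxy}phenyl]methoxy}dimethylsilane F3, which can be chromatographed and stored. K2CO3 in MeOH at 0 °C cleaves the C–Si bond just before use, and 11 is taken into step 10 as a solution without chromatography.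

Step 9. The product may hydrolyse or transfer its acetyl group during isolation, because a 4-acyloxy pyrone with an ester at C3 is a vinylogous mixed anhydride; acylation at the lactone oxygen instead of O4 is a lesser risk. The fallback sets out from 15 and returns at 19; it carries the C4 oxygen as an arenesulfonate. TsCl and Et3N convert 15 into methyl 6-methyl-4-{[(4-methylphenyl)sulfonyl]oxy}-2-oxo-2H-pyran-3-carboxylate F4, a robust and more electron-poor diene. Cycloaddition with 11 under the conditions of step 10 passes through the bridged lactone methyl 8-[2-({[tert-butyl(dimethyl)silyl]oxy}methyl)-4-methoxy-6-(methoxymethoxy)phenoxy]-1-methyl-5-{[(4-methylphenyl)sulfonyl]oxy}-3-oxo-2-oxabicyclo[2.2.2]octa-5,7-diene-4-carboxylate F5 and gives methyl 2-[2-({[tert-butyl(dimethyl)silyl]oxy}methyl)-4-methoxy-6-(methoxymethoxy)phenoxy]-4-methyl-6-{[(4-methylphenyl)sulfonyl]oxy}benzoate F6. Reductive S–O cleavage with Mg in MeOH then gives 19.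

Step 3. Alkylation may occur at the wrong phenoxide or at both, since the selectivity rests only on the different nucleophilicity of two oxides in one dianion. The fallback sets out from 3 and returns at 4; it protects both oxygens and then frees one. Excess MOMCl with i-Pr2NEt gives 5-methoxy-2,3-bis(methoxymethoxy)benzaldehyde F7. MgBr2·OEt2 in Et2O–CH2Cl2 then removes only the acetal ortho to the formyl group, which is activated by chelation, to give 4.

Step 2. The aldehyde may disproportionate or the catechol may be oxidised by air under hot alkali, and the C–Br hydrolysis may stall, because the substrate is an electron-rich phenoxide. The fallback sets out from 2 and returns at 4, so it also bypasses step 3. BnBr and K2CO3 in DMF give 2-(benzyloxy)-3-bromo-5-methoxybenzaldehyde F8. Miyaura borylation (B2pin2, Pd(dppf)Cl2, KOAc, dioxane, 90 °C) gives 2-(benzyloxy)-5-methoxy-3-(4,4,5,5-tetramethyl-1,3,2-dioxaborolan-2-yl)benzaldehyde F9. Oxidation with NaBO3·4H2O in THF–H2O gives 2-(benzyloxy)-3-hydroxy-5-methoxybenzaldehyde F10, and MOMCl with i-Pr2NEt gives 2-(benzyloxy)-5-methoxy-3-(methoxymethoxy)benzaldehyde F11. Hydrogenolysis of the benzyl ether (H2, Pd/C, EtOAc) then gives 4.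

## Further compounds

F1 | step 10 | methyl 2,6-difluoro-4-methylbenzoate | COC(=O)c1c(F)cc(C)cc1F
F2 | step 10 | methyl 2-[2-({[tert-butyl(dimethyl)silyl]oxy}methyl)-4-methoxy-6-(methoxymethoxy)phenoxy]-6-fluoro-4-methylbenzoate | COC(=O)c1c(F)cc(C)cc1Oc1c(CO[Si](C)(C)C(C)(C)C)cc(OC)cc1OCOC
F3 | step 7 | tert-butyl{[5-methoxy-3-(methoxymethoxy)-2-{[(trimethylsilyl)ethynyl]oxy}phenyl]methoxy}dimethylsilane | C[Si](C)(C)C#COc1c(CO[Si](C)(C)C(C)(C)C)cc(OC)cc1OCOC
F4 | step 9 | methyl 6-methyl-4-{[(4-methylphenyl)sulfonyl]oxy}-2-oxo-2H-pyran-3-carboxylate | COC(=O)C1=C(OS(=O)(=O)c2ccc(C)cc2)C=C(C)OC1=O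
F5 | step 9 | methyl 8-[2-({[tert-butyl(dimethyl)silyl]oxy}methyl)-4-methoxy-6-(methoxymethoxy)phenoxy]-1-methyl-5-{[(4-methylphenyl)sulfonyl]oxy}-3-oxo-2-oxabicyclo[2.2.2]octa-5,7-diene-4-carboxylate (racemic) | COC(=O)C12C(=O)OC(C)(C=C1OS(=O)(=O)c1ccc(C)cc1)C=C2Oc1c(CO[Si](C)(C)C(C)(C)C)cc(OC)cc1OCOC
F6 | step 9 | methyl 2-[2-({[tert-butyl(dimethyl)silyl]oxy}methyl)-4-methoxy-6-(methoxymethoxy)phenoxy]-4-methyl-6-{[(4-methylphenyl)sulfonyl]oxy}benzoate | COC(=O)c1c(OS(=O)(=O)c2ccc(C)cc2)cc(C)cc1Oc1c(CO[Si](C)(C)C(C)(C)C)cc(OC)cc1OCOC
F7 | step 3 | 5-methoxy-2,3-bis(methoxymethoxy)benzaldehyde | COCOc1cc(OC)cc(C=O)c1OCOC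
F8 | step 2 | 2-(benzyloxy)-3-bromo-5-methoxybenzaldehyde | COc1cc(Br)c(OCc2ccccc2)c(C=O)c1
F9 | step 2 | 2-(benzyloxy)-5-methoxy-3-(4,4,5,5-tetramethyl-1,3,2-dioxaborolan-2-yl)benzaldehyde | COc1cc(B2OC(C)(C)C(C)(C)O2)c(OCc2ccccc2)c(C=O)c1
F10 | step 2 | 2-(benzyloxy)-3-hydroxy-5-methoxybenzaldehyde | COc1cc(O)c(OCc2ccccc2)c(C=O)c1
F11 | step 2 | 2-(benzyloxy)-5-methoxy-3-(methoxymethoxy)benzaldehyde | COCOc1cc(OC)cc(C=O)c1OCc1ccccc1
A1 | alternative 1 | [2-methoxy-6-methyl-9-oxo-8-{[(trifluoromethyl)sulfonyl]oxy}-9H-xanthen-4-yl]methyl acetate | Cc1cc(OS(=O)(=O)C(F)(F)F)c2C(=O)c3cc(OC)cc(COC(C)=O)c3Oc2c1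
A2 | alternative 1 | [8-methoxy-3-methyl-11-oxo-1-{[(trifluoromethyl)sulfonyl]oxy}-11H-dibenzo[b,e][1,4]dioxepin-6-yl]methyl acetate | Cc1cc(OS(=O)(=O)C(F)(F)F)c2C(=O)Oc3cc(OC)cc(COC(C)=O)c3Oc2c1
A3 | alternative 2 | methyl (3E)-4-methoxy-7-[2-(methoxycarbonyl)-3-(methoxymethoxy)-5-methylphenoxy]-2,6-dioxohept-3-enoate | COC(=O)C(=O)/C=C(/OC)CC(=O)COc1cc(C)cc(OCOC)c1C(=O)OC
A4 | alternative 2 | methyl 3-hydroxy-5-methoxy-2-[2-(methoxycarbonyl)-3-(methoxymethoxy)-5-methylphenoxy]benzoate | COC(=O)c1cc(OC)cc(O)c1Oc1cc(C)cc(OCOC)c1C(=O)OC
A5 | alternative 3 | methyl 2-{[(1E)-2-({[tert-butyl(dimethyl)silyl]oxy}methyl)-4-diazo-3-oxobut-1-en-1-yl]oxy}-6-(methoxymethoxy)-4-methylbenzoate | [N-]=[N+]=CC(=O)/C(CO[Si](C)(C)C(C)(C)C)=C/Oc1cc(C)cc(OCOC)c1C(=O)OC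
A6 | alternative 3 | methoxyethyne (methoxyacetylene) | COC#C
A7 | alternative 3 | methyl 2-[2-({[tert-butyl(dimethyl)silyl]oxy}methyl)-6-hydroxy-4-methoxyphenoxy]-6-(methoxymethoxy)-4-methylbenzoate | COc1cc(O)c(Oc2cc(C)cc(OCOC)c2C(=O)OC)c(CO[Si](C)(C)C(C)(C)C)c1
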